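Everything rests on making the benzo ring of the tetralone (C4a, C5, C6, C7, C8, C8a), a symmetric 6,7-dioxygenated arene, last and from three alkynes. A cobalt-catalysed [2+2+2] cycloaddition of an acyclic 1,7-diyne with bis(pinacolboryl)acetylene creates C4a–C8a, C5–C6 and C7–C8 at once, so ring B and the aromatic ring arise in a single operation and boron sits on C6 and C7, the two carbons that must bear oxygen. The precursor is the open-chain ynone 6-aryl-4,5-dimethylocta-1,7-diyn-3-one, which already carries C2, C3 and C4. C4 is set by catalytic conjugate alkynylation, C3 by auxiliary-controlled methylation and C2 by a final equilibration.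

Key step: step 11

Remarks on the chemistry
- Notation: Ar = 3-(benzyloxy)-4-methoxyphenyl; C1–C8a are the tetralone locants. The target is (2S,3R,4R), i.e. 2,3-trans and 3,4-cis.
- Enolate propargylation through cobalt-stabilised propargyl cations is syn-selective and would place the C3 methyl and C4 aryl groups trans on ring B. For the cis target, C4 is therefore set by asymmetric conjugate alkynylation and C3 by methylation under control of the (R)-configured auxiliary.
- Assumption: the sense of induction in step 2 is not predicted here; the ligand antipode that delivers (R)-5 is used (to be confirmed on acid 6).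
- Assumption: the enolisable C2 is carried as both epimers from 14 to 22 (SMILES leave it open there) and is fixed thermodynamically in step 14.

Step 1
Reactants: 1 3-(benzyloxy)-4-methoxybenzaldehyde; 2 Meldrum's acid
Product: 3 5-(Ar-methylidene)-2,2-dimethyl-1,3-dioxane-4,6-dione
Conditions: pyrrolidine (10 mol %), AcOH (10 mol %), PhMe, rt
Reagents that add atoms: none
Why: Knoevenagel condensation of the highly acidic cyclic malonate with an aryl aldehyde; the acceptor is symmetric, so no alkene-geometry question arises.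

Step 2
Reactants: 3; 4 ethynyltrimethylsilane
Product: 5 5-[(1R)-1-Ar-3-(trimethylsilyl)prop-2-yn-1-yl]-2,2-dimethyl-1,3-dioxane-4,6-dione
Conditions: [Rh(OAc)(C2H4)2]2 (2.5 mol %), 3,5-xylyl-MeO-BIPHEP (5.5 mol %, antipode giving (R)-5), 4 (3 equiv), 1,4-dioxane/H2O, rt
Reagents that add atoms: none
Why: Rhodium-catalysed asymmetric conjugate alkynylation of an arylidene Meldrum's acid: an alkynyl complex of monovalent rhodium adds 1,4 to the doubly activated alkene and the atropisomeric bisphosphine selects the alkene face, which sets C4 by catalyst control.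

Step 3
Reactants: 5
Product: 6 (3R)-3-Ar-5-(trimethylsilyl)pent-4-ynoic acid
Conditions: DMF/H2O (10:1), 100 °C
Reagents that add atoms: water, O
Why: Hydrolytic ring opening of the monosubstituted Meldrum's acid followed by decarboxylation; the neutral medium should leave the C–Si bond and the propargylic centre untouched.

Step 4
Reactants: 6; 7 (4R)-4-benzyl-1,3-oxazolidin-2-one
Product: 9 (4R)-4-benzyl-3-[(3R)-3-Ar-5-(trimethylsilyl)pent-4-ynoyl]-1,3-oxazolidin-2-one, via mixed pivalic anhydride 8 (not isolated)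
Conditions: PivCl, Et3N, THF, −20 °C; then LiCl, 7, −20 °C → rt
Reagents that add atoms: pivaloyl chloride, CC(C)(C)C(=O)Cl (its atoms appear in 8 only)
Why: N-acylation of the oxazolidinone through a mixed anhydride with LiCl/Et3N activation, a mild protocol that needs no strong base and so cannot disturb the silylalkyne or C4.

Step 5
Reactants: 9
Product: 10 (4R)-4-benzyl-3-[(2R,3R)-3-Ar-2-methyl-5-(trimethylsilyl)pent-4-ynoyl]-1,3-oxazolidin-2-one
Conditions: NaN(SiMe3)2, THF, −78 °C; MeI, −78 → −40 °C
Reagents that add atoms: iodomethane, CI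
Why: Evans asymmetric alkylation: the chelated (Z)-enolate formed with NaN(SiMe3)2 is methylated on the face away from the benzyl group of the (R)-auxiliary, which sets C3 as R by auxiliary control and places methyl and aryl anti along the chain, hence cis on ring B.

Step 6
Reactants: 10
Product: 11 (2R,3R)-3-Ar-N-methoxy-N,2-dimethyl-5-(trimethylsilyl)pent-4-ynamide
Conditions: MeNH(OMe)·HCl, AlMe3, CH2Cl2, −10 °C → rt
Reagents that add atoms: N,O-dimethylhydroxylamine hydrochloride, CNOC.Cl
Why: Weinreb transamidation: MeAl(Cl)N(OMe)Me attacks the exocyclic imide carbonyl and releases the auxiliary without any free base, so C3 should not epimerise.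

Step 7
Reactants: 11
Product: 12 (3R,4R)-4-Ar-3-methyl-6-(trimethylsilyl)hex-5-yn-2-one
Conditions: MeMgBr, THF, 0 °C
Reagents that add atoms: methylmagnesium bromide, C[Mg]Br
Why: Weinreb ketone synthesis; the chelated tetrahedral adduct of MeMgBr stops at mono-addition and releases the ketone only on aqueous quench.

Step 8
Reactants: 12
Product: 14 (3R,4R)-4-Ar-2,3-dimethyl-6-(trimethylsilyl)hex-5-ynal (both C2 epimers), via methyl enol ether 13 (not isolated)
Conditions: MeOCH2PPh3Cl, KN(SiMe3)2, THF, 0 °C → rt; then 2 M HCl, THF, rt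
Reagents that add atoms: (methoxymethyl)triphenylphosphonium chloride, COC[P+](c1ccccc1)(c1ccccc1)c1ccccc1.[Cl-]; water, O
Why: Wittig methoxymethylenation and acid hydrolysis of the enol ether (one-carbon homologation of a ketone to an aldehyde); C2 is formed by unselective protonation as both epimers, which is tolerated because this centre is equilibrated in step 14.

Step 9
Reactants: 14; 15 ethynylmagnesium bromide
Product: 17 (5R,6S)-6-Ar-4,5-dimethylocta-1,7-diyn-3-ol (mixture at C3 and C4), via silylated diynol 16 (not isolated)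
Conditions: 15, THF, 0 °C; then MeOH, K2CO3, rt
Reagents that add atoms: none
Why: 1,2-Addition of an alkynyl Grignard reagent to the aldehyde, then base-catalysed methanolysis of the alkynyl C–Si bond in the same flask; the carbinol configuration is irrelevant because it is oxidised next.

Step 10
Reactants: 17
Product: 18 (5R,6S)-6-Ar-4,5-dimethylocta-1,7-diyn-3-one (both C4 epimers)
Conditions: Dess–Martin periodinane, NaHCO3, CH2Cl2, 0 °C → rt
Reagents that add atoms: none
Why: Dess–Martin oxidation of the secondary propargylic alcohol under buffered, non-basic conditions, which should spare the terminal ynone and the C5/C6 stereocentres.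

Step 11
Reactants: 18; 19 bis(pinacolboryl)acetylene
Product: 20 (3R,4R)-4-Ar-2,3-dimethyl-6,7-bis(4,4,5,5-tetramethyl-1,3,2-dioxaborolan-2-yl)-3,4-dihydronaphthalen-1(2H)-one (both C2 epimers)
Conditions: CpCo(CO)2 (15 mol %), 19 (4 equiv), PhMe, reflux, hν (visible lamp), slow addition of 18
Reagents that add atoms: none
Why: After loss of CO the CpCo fragment binds both alkynes of 18 and couples them oxidatively to a cobaltacyclopentadiene, forming C4a–C8a; coordination and insertion of 19 into a Co–C bond and reductive elimination then form C5–C6 and C7–C8 and return monovalent cobalt. The closest known reaction type is the cobalt-catalysed cotrimerisation of α,ω-diynes with bis(trimethylsilyl)acetylene or alkynylboronates to fused arenes. Ring B closes by intramolecular alkyne–alkyne oxidative cyclisation of the 1,7-diyne on the metal, and the benzene ring closes by a formal [4+2] addition of the third alkyne across the metallacycle diene. No stereocentre is formed: C3 and C4 lie on the tether and are not touched in the neutral medium, and the enolisable C2 is corrected in step 14. The step needs cross- over self-trimerisation, which is secured by the tether (the two alkynes of 18 couple with each other faster than with a second molecule), by the inability of hindered 19 to trimerise with itself, by its excess and by slow addition of 18; regioselectivity is no issue because 19 is symmetric.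

Step 12
Reactants: 20
Product: 21 (3R,4R)-4-Ar-6,7-dihydroxy-2,3-dimethyl-3,4-dihydronaphthalen-1(2H)-one (both C2 epimers)
Conditions: NaBO3·4H2O, THF/H2O (1:1), rt
Reagents that add atoms: sodium perborate, [Na+].[Na+].O[B-]1(O)OO[B-](O)(O)OO1
Why: Oxidation of both aryl C–B bonds by peroxide attack at boron and 1,2-aryl shift to oxygen; the mild, weakly basic perborate should avoid Dakin-type cleavage of the p-hydroxyaryl ketone.

Step 13
Reactants: 21
Product: 22 (3R,4R)-4-Ar-6,7-dimethoxy-2,3-dimethyl-3,4-dihydronaphthalen-1(2H)-one (both C2 epimers)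
Conditions: MeI, K2CO3, acetone, reflux
Reagents that add atoms: iodomethane, CI
Why: Williamson O-methylation of the two phenols; the third phenolic oxygen is masked as the benzyl ether, which is what differentiates the two aryl rings.

Step 14
Reactants: 22
Product: 23 (2S,3R,4R)-4-Ar-6,7-dimethoxy-2,3-dimethyl-3,4-dihydronaphthalen-1(2H)-one
Conditions: NaOMe (0.2 equiv), MeOH/THF, rt
Reagents that add atoms: none
Why: Base-mediated epimerisation through the enolate under thermodynamic control: with the C4 aryl group pseudoaxial (away from the peri hydrogen at C5) the C3 methyl is equatorial, and the C2 methyl is most stable equatorial and trans to it, which is 2S; the cis epimer would be 1,3-diaxial with the aryl group.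

Step 15
Reactants: 23
Product: 24 (2S,3R,4R)-4-(3-hydroxy-4-methoxyphenyl)-6,7-dimethoxy-2,3-dimethyl-3,4-dihydronaphthalen-1(2H)-one
Conditions: H2 (1 atm), Pd/C (10 %), EtOAc, rt
Reagents that add atoms: none
Why: Hydrogenolysis of the aryl benzyl ether; at one atmosphere and room temperature the electron-rich aryl ketone and the C4–H bond should not be reduced.

Compound list
1 | 3-(benzyloxy)-4-methoxybenzaldehyde (O-benzylisovanillin) | COc1ccc(C=O)cc1OCc1ccccc1 | starting material
2 | 2,2-dimethyl-1,3-dioxane-4,6-dione (Meldrum's acid) | CC1(C)OC(=O)CC(=O)O1 | starting material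
3 | 5-[[3-(benzyloxy)-4-methoxyphenyl]methylidene]-2,2-dimethyl-1,3-dioxane-4,6-dione | COc1ccc(C=C2C(=O)OC(C)(C)OC2=O)cc1OCc1ccccc1 | intermediate
4 | ethynyltrimethylsilane | C#C[Si](C)(C)C | starting material
5 | 5-[(1R)-1-[3-(benzyloxy)-4-methoxyphenyl]-3-(trimethylsilyl)prop-2-yn-1-yl]-2,2-dimethyl-1,3-dioxane-4,6-dione | COc1ccc([C@H](C#C[Si](C)(C)C)C2C(=O)OC(C)(C)OC2=O)cc1OCc1ccccc1 | intermediate
6 | (3R)-3-[3-(benzyloxy)-4-methoxyphenyl]-5-(trimethylsilyl)pent-4-ynoic acid | COc1ccc([C@H](C#C[Si](C)(C)C)CC(=O)O)cc1OCc1ccccc1 | intermediate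
7 | (4R)-4-benzyl-1,3-oxazolidin-2-one | O=C1N[C@H](Cc2ccccc2)CO1 | starting material
8 | mixed anhydride of acid 6 with pivalic acid | COc1ccc([C@H](C#C[Si](C)(C)C)CC(=O)OC(=O)C(C)(C)C)cc1OCc1ccccc1 | intermediate
9 | (4R)-4-benzyl-3-[(3R)-3-[3-(benzyloxy)-4-methoxyphenyl]-5-(trimethylsilyl)pent-4-ynoyl]-1,3-oxazolidin-2-one | COc1ccc([C@H](C#C[Si](C)(C)C)CC(=O)N2[C@H](Cc3ccccc3)COC2=O)cc1OCc1ccccc1 | intermediate
10 | (4R)-4-benzyl-3-[(2R,3R)-3-[3-(benzyloxy)-4-methoxyphenyl]-2-methyl-5-(trimethylsilyl)pent-4-ynoyl]-1,3-oxazolidin-2-one | COc1ccc([C@H](C#C[Si](C)(C)C)[C@@H](C)C(=O)N2[C@H](Cc3ccccc3)COC2=O)cc1OCc1ccccc1 | intermediate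
11 | (2R,3R)-3-[3-(benzyloxy)-4-methoxyphenyl]-N-methoxy-N,2-dimethyl-5-(trimethylsilyl)pent-4-ynamide | COc1ccc([C@H](C#C[Si](C)(C)C)[C@@H](C)C(=O)N(C)OC)cc1OCc1ccccc1 | intermediate
12 | (3R,4R)-4-[3-(benzyloxy)-4-methoxyphenyl]-3-methyl-6-(trimethylsilyl)hex-5-yn-2-one | COc1ccc([C@H](C#C[Si](C)(C)C)[C@@H](C)C(C)=O)cc1OCc1ccccc1 | intermediate
13 | (3R,4R)-4-[3-(benzyloxy)-4-methoxyphenyl]-1-methoxy-2,3-dimethyl-6-(trimethylsilyl)hex-1-en-5-yne (E/Z mixture) | COc1ccc([C@H](C#C[Si](C)(C)C)[C@@H](C)C(C)=COC)cc1OCc1ccccc1 | intermediate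
14 | (3R,4R)-4-[3-(benzyloxy)-4-methoxyphenyl]-2,3-dimethyl-6-(trimethylsilyl)hex-5-ynal (both C2 epimers) | COc1ccc([C@H](C#C[Si](C)(C)C)[C@@H](C)C(C)C=O)cc1OCc1ccccc1 | intermediate
15 | ethynylmagnesium bromide | C#C[Mg]Br | starting material
16 | (5R,6R)-6-[3-(benzyloxy)-4-methoxyphenyl]-4,5-dimethyl-8-(trimethylsilyl)octa-1,7-diyn-3-ol (mixture at C3 and C4) | COc1ccc([C@H](C#C[Si](C)(C)C)[C@@H](C)C(C)C(O)C#C)cc1OCc1ccccc1 | intermediate
17 | (5R,6S)-6-[3-(benzyloxy)-4-methoxyphenyl]-4,5-dimethylocta-1,7-diyn-3-ol (mixture at C3 and C4) | COc1ccc([C@H](C#C)[C@@H](C)C(C)C(O)C#C)cc1OCc1ccccc1 | intermediate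
18 | (5R,6S)-6-[3-(benzyloxy)-4-methoxyphenyl]-4,5-dimethylocta-1,7-diyn-3-one (both C4 epimers; the 4S epimer maps directly onto the target) | COc1ccc([C@H](C#C)[C@@H](C)C(C)C(=O)C#C)cc1OCc1ccccc1 | intermediate
19 | 1,2-bis(4,4,5,5-tetramethyl-1,3,2-dioxaborolan-2-yl)ethyne (bis(pinacolboryl)acetylene) | CC1(C)OB(OC1(C)C)C#CB1OC(C)(C)C(C)(C)O1 | starting material
20 | (3R,4R)-4-[3-(benzyloxy)-4-methoxyphenyl]-2,3-dimethyl-6,7-bis(4,4,5,5-tetramethyl-1,3,2-dioxaborolan-2-yl)-3,4-dihydronaphthalen-1(2H)-one (both C2 epimers) | COc1ccc([C@@H]2c3cc(B4OC(C)(C)C(C)(C)O4)c(B4OC(C)(C)C(C)(C)O4)cc3C(=O)C(C)[C@@H]2C)cc1OCc1ccccc1 | intermediate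
21 | (3R,4R)-4-[3-(benzyloxy)-4-methoxyphenyl]-6,7-dihydroxy-2,3-dimethyl-3,4-dihydronaphthalen-1(2H)-one (both C2 epimers) | COc1ccc([C@@H]2c3cc(O)c(O)cc3C(=O)C(C)[C@@H]2C)cc1OCc1ccccc1 | intermediate
22 | (3R,4R)-4-[3-(benzyloxy)-4-methoxyphenyl]-6,7-dimethoxy-2,3-dimethyl-3,4-dihydronaphthalen-1(2H)-one (both C2 epimers) | COc1ccc([C@@H]2c3cc(OC)c(OC)cc3C(=O)C(C)[C@@H]2C)cc1OCc1ccccc1 | intermediate
23 | (2S,3R,4R)-4-[3-(benzyloxy)-4-methoxyphenyl]-6,7-dimethoxy-2,3-dimethyl-3,4-dihydronaphthalen-1(2H)-one | COc1ccc([C@@H]2c3cc(OC)c(OC)cc3C(=O)[C@@H](C)[C@@H]2C)cc1OCc1ccccc1 | intermediate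
24 | (2S,3R,4R)-4-(3-hydroxy-4-methoxyphenyl)-6,7-dimethoxy-2,3-dimethyl-3,4-dihydronaphthalen-1(2H)-one (CNP0170223.1) | COc1ccc([C@@H]2c3cc(OC)c(OC)cc3C(=O)[C@@H](C)[C@@H]2C)cc1O | target

Total step count: 15
Longest linear sequence: 15 steps (1 → 24)

Steps most likely to fail

Step 11. The electron-poor terminal ynone may be consumed by oligomerisation or self-trimerisation before the cobaltacycle captures the hindered alkyne. The fallback moves the cycloaddition one step earlier, to the carbinol oxidation level, where no Michael acceptor is present. It sets out from diynol 17: cotrimerisation with 19 (CpCo(CO)2, PhMe, reflux, hν, slow addition) should give (3R,4R)-4-Ar-2,3-dimethyl-6,7-bis(pinacolboryl)-1,2,3,4-tetrahydronaphthalen-1-ol F1 as a mixture at C1 and C2. Oxidation of its benzylic alcohol with MnO2 in CH2Cl2 comes back to the route at 20.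

Step 8. Reversible enolisation of ketone 12 by the basic ylide may erode the C3 configuration, or the α-branched ketone may olefinate too slowly. The fallback avoids a basic carbon nucleophile. It sets out from 12: methylenation with Cp2TiMe2 (PhMe, 65 °C) should give (3R,4R)-4-Ar-2,3-dimethyl-6-(trimethylsilyl)hex-1-en-5-yne F2. Hydroboration of the terminal alkene with 9-BBN and oxidation with NaBO3·4H2O should give the primary alcohol (3R,4R)-4-Ar-2,3-dimethyl-6-(trimethylsilyl)hex-5-yn-1-ol F3 (both C2 epimers). Dess–Martin oxidation comes back to the route at 14.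

Step 2. Facial discrimination or catalyst turnover may be insufficient with this electron-rich arylidene. The fallback secures C4 by separating auxiliary diastereomers instead of by catalysis. It sets out from 3: uncatalysed conjugate addition of [(trimethylsilyl)ethynyl]magnesium bromide (from 4 and EtMgBr, THF, −40 °C) should give the racemic Meldrum's acid adduct F4. Decarboxylative hydrolysis as in step 3 gives the racemic pentynoic acid F5. Acylation of 7 as in step 4, via the racemic mixed pivalic anhydride F6, gives 9 together with its (3S)-epimeric imide F7; the two are separated by chromatography or crystallisation, and the route resumes at 9.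

Further compounds
F1 | step 11 | (3R,4R)-4-[3-(benzyloxy)-4-methoxyphenyl]-2,3-dimethyl-6,7-bis(4,4,5,5-tetramethyl-1,3,2-dioxaborolan-2-yl)-1,2,3,4-tetrahydronaphthalen-1-ol (mixture at C1 and C2) | COc1ccc([C@@H]2c3cc(B4OC(C)(C)C(C)(C)O4)c(B4OC(C)(C)C(C)(C)O4)cc3C(O)C(C)[C@@H]2C)cc1OCc1ccccc1
F2 | step 8 | (3R,4R)-4-[3-(benzyloxy)-4-methoxyphenyl]-2,3-dimethyl-6-(trimethylsilyl)hex-1-en-5-yne | COc1ccc([C@H](C#C[Si](C)(C)C)[C@@H](C)C(C)=C)cc1OCc1ccccc1
F3 | step 8 | (3R,4R)-4-[3-(benzyloxy)-4-methoxyphenyl]-2,3-dimethyl-6-(trimethylsilyl)hex-5-yn-1-ol (both C2 epimers) | COc1ccc([C@H](C#C[Si](C)(C)C)[C@@H](C)C(C)CO)cc1OCc1ccccc1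
F4 | step 2 | racemic 5-[1-[3-(benzyloxy)-4-methoxyphenyl]-3-(trimethylsilyl)prop-2-yn-1-yl]-2,2-dimethyl-1,3-dioxane-4,6-dione | COc1ccc(C(C#C[Si](C)(C)C)C2C(=O)OC(C)(C)OC2=O)cc1OCc1ccccc1
F5 | step 2 | racemic 3-[3-(benzyloxy)-4-methoxyphenyl]-5-(trimethylsilyl)pent-4-ynoic acid | COc1ccc(C(C#C[Si](C)(C)C)CC(=O)O)cc1OCc1ccccc1
F6 | step 2 | racemic mixed anhydride of F5 with pivalic acid | COc1ccc(C(C#C[Si](C)(C)C)CC(=O)OC(=O)C(C)(C)C)cc1OCc1ccccc1
F7 | step 2 | (4R)-4-benzyl-3-[(3S)-3-[3-(benzyloxy)-4-methoxyphenyl]-5-(trimethylsilyl)pent-4-ynoyl]-1,3-oxazolidin-2-one | COc1ccc([C@@H](C#C[Si](C)(C)C)CC(=O)N2[C@H](Cc3ccccc3)COC2=O)cc1OCc1ccccc1
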